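**Plan**

- Cuts: the aryl ether C–O bond; the ring bonds C-1–C-6 and C-3–C-4 (ring: C-1 CHOH, C-2 CMe2, C-3 CH with the chain, C-4 C(OH)Me, C-5 and C-6 CH2), which releases but-3-en-2-one (C-4, its methyl, C-5, C-6) from an open-chain ynal; the bond between the alkyne and the CH2 next to the side-chain carbinol (acetylide plus epoxide).
- Forward: (S)-citramalic acid gives a silyl-protected epoxide; acetylide opening joins it to the ring precursor; oxidation gives the ynal; the single carbocycle arises in one flask by Stetter addition at C-1 and nickel-catalysed reductive alkyne–ketone cyclization at C-3/C-4; ketone reduction, alkene hydrogenation, desilylation and aryl ether formation follow.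
- Enabling feature: both new bonds end at the oxygen-bearing ring carbons C-1 and C-4. C-1 sits on the quaternary C-2, so it can be a formyl carbon that cannot enolize and serves as acyl anion; C-3 can be an alkyne carbon that afterwards carries an exocyclic alkene.
- Stereochemistry: side-chain carbinol from the chiral pool; C-4 from the chiral ligand on nickel; C-1 from axial hydride attack; C-3 from hydroxyl-directed hydrogenation.

Key step: step 6

Assumption: the ligand in step 6 is used as the enantiomer that delivers the 4S carbinol; the facial sense shown by a model alkynone would settle the choice.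

Step 1
Reactants: 1 (S)-citramalic acid, (2S)-2-hydroxy-2-methylbutanedioic acid
Product: 2 (2S)-2-methylbutane-1,2,4-triol
Conditions: BH3·SMe2, B(OMe)3, THF, 0 °C to rt; then MeOH
Reagents that add atoms: none
Why: Borane reduction of both carboxylic acids to primary alcohols should leave the tertiary carbinol centre from the chiral pool untouched.

Step 2
Reactants: 2 (2S)-2-methylbutane-1,2,4-triol
Product: 3 (2S)-4-[(tert-butyldiphenylsilyl)oxy]-2-methylbutane-1,2-diol
Conditions: tert-butyl(chloro)diphenylsilane (1 equiv), imidazole, CH2Cl2, −20 °C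
Reagents that add atoms: tert-butyl(chloro)diphenylsilane, CC(C)(C)[Si](Cl)(c1ccccc1)c1ccccc1
Why: Selective silylation: the bulky silyl chloride should take the unhindered primary hydroxyl at C-4 in preference to the neopentyl-type primary and the tertiary hydroxyl.

Step 3
Reactants: 3 (2S)-4-[(tert-butyldiphenylsilyl)oxy]-2-methylbutane-1,2-diol
Product: 4 tert-butyl{2-[(2S)-2-methyloxiran-2-yl]ethoxy}diphenylsilane
Conditions: NaH (2.2 equiv), 1-(p-tolylsulfonyl)imidazole, THF, 0 °C to rt
Reagents that add atoms: none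
Why: One-pot epoxide formation (sulfonylation of the primary alkoxide, then 3-exo-tet intramolecular Williamson displacement by the tertiary alkoxide) breaks no bond at the stereocentre, so its configuration is kept.

Step 4
Reactants: 5 2,2-dimethylbut-3-yn-1-ol; 4 tert-butyl{2-[(2S)-2-methyloxiran-2-yl]ethoxy}diphenylsilane
Product: 6 (6R)-8-[(tert-butyldiphenylsilyl)oxy]-2,2,6-trimethyloct-3-yne-1,6-diol
Conditions: n-BuLi (2.1 equiv), THF–DMPU, −78 °C; then 4, −78 to 45 °C; H2O
Reagents that add atoms: none
Why: SN2 opening of the 2,2-disubstituted epoxide at its CH2 by the lithium acetylide of the alkynol dianion should give the tertiary homopropargylic alcohol with the carbinol centre untouched.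

Step 5
Reactants: 6 (6R)-8-[(tert-butyldiphenylsilyl)oxy]-2,2,6-trimethyloct-3-yne-1,6-diol
Product: 7 (6R)-8-[(tert-butyldiphenylsilyl)oxy]-6-hydroxy-2,2,6-trimethyloct-3-ynal
Conditions: 1,1,1-triacetoxy-1,1-dihydro-1,2-benziodoxol-3(1H)-one, CH2Cl2, rt
Reagents that add atoms: none
Why: Hypervalent-iodine oxidation of the primary alcohol should stop at the aldehyde, which has no α-hydrogen, while the tertiary alcohol cannot be oxidized.

Step 6
Reactants: 7 (6R)-8-[(tert-butyldiphenylsilyl)oxy]-6-hydroxy-2,2,6-trimethyloct-3-ynal; 8 but-3-en-2-one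
Product: 11 (3E,4S)-3-{(3R)-5-[(tert-butyldiphenylsilyl)oxy]-3-hydroxy-3-methylpentylidene}-4-hydroxy-2,2,4-trimethylcyclohexan-1-one, via alkynyl 1,4-diketone 9 (not isolated), via triethylsilyl ether 10 (not isolated)
Conditions: 3-benzyl-5-(2-hydroxyethyl)-4-methylthiazolium chloride (20 mol %), Et3N (50 mol %), 8 (1.5 equiv), 1,4-dioxane, 70 °C; volatiles removed; then Ni(cod)2 (10 mol %), AntPhos [4-(anthracen-9-yl)-3-tert-butyl-2,3-dihydrobenzo[d][1,3]oxaphosphole, 12 mol %; the antipode that gives (4S)-10], Et3SiH, 1,4-dioxane, rt; then HF·pyridine, pyridine, THF, 0 °C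
Reagents that add atoms: none
Why: The thiazol-2-ylidene adds to the α-quaternary aldehyde, which cannot enolize, and the resulting acyl-anion equivalent adds 1,4 to but-3-en-2-one (Stetter reaction), forming the C-1–C-6 bond of 9. In the same flask zerovalent nickel with the P-chiral monophosphine joins the alkyne carbon and the methyl ketone by oxidative cyclization to an oxanickelacyclopentene, which triethylsilane opens by σ-bond metathesis and C–H reductive elimination, forming the C-3–C-4 bond. The ring closes in the 6-exo-dig mode, and syn addition of carbon and hydrogen across the alkyne fixes the E-alkylidene. The new tertiary carbinol C-4 is set by the ligand, which selects the ketone face in the oxidative cyclization; the remote side-chain centre has no say. The step needs chemoselection between the two ketones and between ring closure and intermolecular coupling: the C-1 ketone could only close a three-membered ring, and the gem-dimethyl group holds alkyne and methyl ketone together. The closest known reaction types are the thiazolium-catalysed Stetter reaction of α,α-dialkyl aldehydes and the nickel-catalysed enantioselective reductive cyclization of alkynones.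

Step 7
Reactants: 11 (3E,4S)-3-{(3R)-5-[(tert-butyldiphenylsilyl)oxy]-3-hydroxy-3-methylpentylidene}-4-hydroxy-2,2,4-trimethylcyclohexan-1-one
Product: 12 (1R,3E,4S)-3-{(3R)-5-[(tert-butyldiphenylsilyl)oxy]-3-hydroxy-3-methylpentylidene}-2,2,4-trimethylcyclohexane-1,4-diol
Conditions: NaBH4, MeOH, −40 °C
Reagents that add atoms: none
Why: Borohydride reduction of the ketone: hydride should add along the axial path on the face away from the axial C-4 hydroxyl (the sp2 ring carbon C-3 gives no syn-axial hindrance), so the new C-1 hydroxyl is equatorial and cis to the C-4 hydroxyl.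

Step 8
Reactants: 12 (1R,3E,4S)-3-{(3R)-5-[(tert-butyldiphenylsilyl)oxy]-3-hydroxy-3-methylpentylidene}-2,2,4-trimethylcyclohexane-1,4-diol
Product: 13 (1R,3S,4S)-3-{(3R)-5-[(tert-butyldiphenylsilyl)oxy]-3-hydroxy-3-methylpentyl}-2,2,4-trimethylcyclohexane-1,4-diol
Conditions: H2 (1 atm), [Ir(cod)(PCy3)(py)]PF6 (5 mol %), CH2Cl2, rt
Reagents that add atoms: none
Why: Hydroxyl-directed homogeneous hydrogenation: the cationic iridium centre bound to the allylic C-4 hydroxyl (and the cis C-1 hydroxyl) should deliver hydrogen to the alkene face syn to them, which sets C-3 with the side chain trans to the C-4 hydroxyl.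

Step 9
Reactants: 13 (1R,3S,4S)-3-{(3R)-5-[(tert-butyldiphenylsilyl)oxy]-3-hydroxy-3-methylpentyl}-2,2,4-trimethylcyclohexane-1,4-diol
Product: 14 (1R,3S,4S)-3-[(3R)-3,5-dihydroxy-3-methylpentyl]-2,2,4-trimethylcyclohexane-1,4-diol
Conditions: tetrabutylammonium fluoride, THF, rt
Reagents that add atoms: none
Why: Fluoride-induced cleavage of the silyl ether should free the primary alcohol without touching any stereocentre.

Step 10
Reactants: 14 (1R,3S,4S)-3-[(3R)-3,5-dihydroxy-3-methylpentyl]-2,2,4-trimethylcyclohexane-1,4-diol; 15 7-hydroxy-2H-chromen-2-one (umbelliferone)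
Product: 16 7-{[(3R)-5-[(1S,3R,6S)-3,6-dihydroxy-2,2,6-trimethylcyclohexyl]-3-hydroxy-3-methylpentyl]oxy}-2H-chromen-2-one (CNP0210598.1)
Conditions: PPh3, diisopropyl azodicarboxylate, THF, 0 °C to rt
Reagents that add atoms: none
Why: Mitsunobu etherification: only the unhindered primary hydroxyl should be activated and displaced by the acidic phenol, while the neopentyl secondary and the two tertiary hydroxyls stay inert and no stereocentre is involved.

**Compound list**

1 | (S)-citramalic acid, (2S)-2-hydroxy-2-methylbutanedioic acid | C[C@](O)(CC(=O)O)C(=O)O | starting material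
2 | (2S)-2-methylbutane-1,2,4-triol | C[C@](O)(CCO)CO | intermediate
3 | (2S)-4-[(tert-butyldiphenylsilyl)oxy]-2-methylbutane-1,2-diol | C[C@](O)(CCO[Si](c1ccccc1)(c1ccccc1)C(C)(C)C)CO | intermediate
4 | tert-butyl{2-[(2S)-2-methyloxiran-2-yl]ethoxy}diphenylsilane | C[C@]1(CCO[Si](c2ccccc2)(c2ccccc2)C(C)(C)C)CO1 | intermediate
5 | 2,2-dimethylbut-3-yn-1-ol | OCC(C)(C)C#C | starting material
6 | (6R)-8-[(tert-butyldiphenylsilyl)oxy]-2,2,6-trimethyloct-3-yne-1,6-diol | OCC(C)(C)C#CC[C@@](C)(O)CCO[Si](c1ccccc1)(c1ccccc1)C(C)(C)C | intermediate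
7 | (6R)-8-[(tert-butyldiphenylsilyl)oxy]-6-hydroxy-2,2,6-trimethyloct-3-ynal | O=CC(C)(C)C#CC[C@@](C)(O)CCO[Si](c1ccccc1)(c1ccccc1)C(C)(C)C | intermediate
8 | but-3-en-2-one | C=CC(C)=O | starting material
9 | (10R)-12-[(tert-butyldiphenylsilyl)oxy]-10-hydroxy-6,6,10-trimethyldodec-7-yne-2,5-dione | CC(=O)CCC(=O)C(C)(C)C#CC[C@@](C)(O)CCO[Si](c1ccccc1)(c1ccccc1)C(C)(C)C | intermediate
10 | (3E,4S)-3-{(3R)-5-[(tert-butyldiphenylsilyl)oxy]-3-hydroxy-3-methylpentylidene}-2,2,4-trimethyl-4-[(triethylsilyl)oxy]cyclohexan-1-one | CC1(C)C(=O)CC[C@](C)(O[Si](CC)(CC)CC)/C1=C/C[C@@](C)(O)CCO[Si](c1ccccc1)(c1ccccc1)C(C)(C)C | intermediate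
11 | (3E,4S)-3-{(3R)-5-[(tert-butyldiphenylsilyl)oxy]-3-hydroxy-3-methylpentylidene}-4-hydroxy-2,2,4-trimethylcyclohexan-1-one | CC1(C)C(=O)CC[C@](C)(O)/C1=C/C[C@@](C)(O)CCO[Si](c1ccccc1)(c1ccccc1)C(C)(C)C | intermediate
12 | (1R,3E,4S)-3-{(3R)-5-[(tert-butyldiphenylsilyl)oxy]-3-hydroxy-3-methylpentylidene}-2,2,4-trimethylcyclohexane-1,4-diol | CC1(C)[C@H](O)CC[C@](C)(O)/C1=C/C[C@@](C)(O)CCO[Si](c1ccccc1)(c1ccccc1)C(C)(C)C | intermediate
13 | (1R,3S,4S)-3-{(3R)-5-[(tert-butyldiphenylsilyl)oxy]-3-hydroxy-3-methylpentyl}-2,2,4-trimethylcyclohexane-1,4-diol | CC1(C)[C@H](O)CC[C@](C)(O)[C@H]1CC[C@@](C)(O)CCO[Si](c1ccccc1)(c1ccccc1)C(C)(C)C | intermediate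
14 | (1R,3S,4S)-3-[(3R)-3,5-dihydroxy-3-methylpentyl]-2,2,4-trimethylcyclohexane-1,4-diol | CC1(C)[C@H](O)CC[C@](C)(O)[C@H]1CC[C@@](C)(O)CCO | intermediate
15 | 7-hydroxy-2H-chromen-2-one (umbelliferone) | Oc1ccc2ccc(=O)oc2c1 | starting material
16 | 7-{[(3R)-5-[(1S,3R,6S)-3,6-dihydroxy-2,2,6-trimethylcyclohexyl]-3-hydroxy-3-methylpentyl]oxy}-2H-chromen-2-one | CC1(C)[C@H](O)CC[C@](C)(O)[C@H]1CC[C@@](C)(O)CCOc1ccc2ccc(=O)oc2c1 | target

**Count and risks**

Total steps: 10. Longest linear sequence: 10 steps (1 to 16).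

Step 6 is the most likely to fail. The acyl-anion equivalent may form slowly from the hindered aldehyde, carbene carried over may give an unselective nickel catalyst, or facial control in the oxidative cyclization may be incomplete. The fallback separates the two bond formations and replaces the acyl-anion chemistry. Setting out from 7, addition of [2-(2-methyl-1,3-dioxolan-2-yl)ethyl]magnesium bromide (THF, 0 °C) should give (8R)-10-[(tert-butyldiphenylsilyl)oxy]-4,4,8-trimethyl-1-(2-methyl-1,3-dioxolan-2-yl)dec-5-yne-3,8-diol F1 as both C-3 epimers. Oxidation with the periodinane of step 5 should give (8R)-10-[(tert-butyldiphenylsilyl)oxy]-8-hydroxy-4,4,8-trimethyl-1-(2-methyl-1,3-dioxolan-2-yl)dec-5-yn-3-one F2. Mild hydrolysis of the dioxolane (pyridinium p-toluenesulfonate, wet acetone) comes back to the route at 9, now isolated, which is then cyclized on its own under the nickel conditions of step 6.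

Step 8 is the second risk. The side-chain tertiary hydroxyl may compete for the iridium centre, or hydrogen may approach from the open face, so that facial selectivity is lost. The fallback masks the competing hydroxyl in a temporary ring. Setting out from 12, tetrabutylammonium fluoride should give (1R,3E,4S)-3-[(3R)-3,5-dihydroxy-3-methylpentylidene]-2,2,4-trimethylcyclohexane-1,4-diol F3. 2,2-Dimethoxypropane with pyridinium p-toluenesulfonate should tie the side-chain 1,3-diol into (1R,3E,4S)-2,2,4-trimethyl-3-{2-[(4R)-2,2,4-trimethyl-1,3-dioxan-4-yl]ethylidene}cyclohexane-1,4-diol F4. Hydrogenation with [Ir(cod)(PCy3)(py)]PF6, now directed only by the ring hydroxyls, should give (1R,3S,4S)-2,2,4-trimethyl-3-{2-[(4R)-2,2,4-trimethyl-1,3-dioxan-4-yl]ethyl}cyclohexane-1,4-diol F5. Aqueous acetic acid comes back to the route at 14.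

Step 7 is the third risk. Hydride may attack along the equatorial path or be delivered internally from the C-4 alkoxide, which would erode the cis selectivity. The fallback replaces substrate control by reagent control. Setting out from 11, oxazaborolidine-catalysed borane reduction (CBS reduction; (S)-2-methyl-CBS-oxazaborolidine, excess BH3·SMe2, THF, −20 °C) should distinguish the tert-alkyl from the primary alkyl flank of the ketone and come back to the route at 12. It makes no new compound (F0).

**Further compounds**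

F1 | step 6 | (8R)-10-[(tert-butyldiphenylsilyl)oxy]-4,4,8-trimethyl-1-(2-methyl-1,3-dioxolan-2-yl)dec-5-yne-3,8-diol (both C-3 epimers) | CC1(CCC(O)C(C)(C)C#CC[C@@](C)(O)CCO[Si](c2ccccc2)(c2ccccc2)C(C)(C)C)OCCO1
F2 | step 6 | (8R)-10-[(tert-butyldiphenylsilyl)oxy]-8-hydroxy-4,4,8-trimethyl-1-(2-methyl-1,3-dioxolan-2-yl)dec-5-yn-3-one | CC1(CCC(=O)C(C)(C)C#CC[C@@](C)(O)CCO[Si](c2ccccc2)(c2ccccc2)C(C)(C)C)OCCO1
F3 | step 8 | (1R,3E,4S)-3-[(3R)-3,5-dihydroxy-3-methylpentylidene]-2,2,4-trimethylcyclohexane-1,4-diol | CC1(C)[C@H](O)CC[C@](C)(O)/C1=C/C[C@@](C)(O)CCO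
F4 | step 8 | (1R,3E,4S)-2,2,4-trimethyl-3-{2-[(4R)-2,2,4-trimethyl-1,3-dioxan-4-yl]ethylidene}cyclohexane-1,4-diol | CC1(C)[C@H](O)CC[C@](C)(O)/C1=C/C[C@]1(C)CCOC(C)(C)O1
F5 | step 8 | (1R,3S,4S)-2,2,4-trimethyl-3-{2-[(4R)-2,2,4-trimethyl-1,3-dioxan-4-yl]ethyl}cyclohexane-1,4-diol | CC1(C)[C@H](O)CC[C@](C)(O)[C@H]1CC[C@]1(C)CCOC(C)(C)O1
F0 | step 7 | none | none
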